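## The problem

Asperimide C (20) joins two ring systems through one methylene: a (3S)-3-hydroxy-2,2-dimethylchroman substituted at C7, and a maleimide whose C3' carries that methylene and whose C4' carries a 4-hydroxyphenyl group. The only stereocentre, C3 of the chroman, lies next to the quaternary C2 and far from the imide. Nothing in the molecule can direct it and it directs nothing, so it has to be set by a catalyst-controlled step and then carried unchanged. The harder constructional problem is the maleimide: C3'=C4' is tetrasubstituted, necessarily cis, and differently substituted at its two ends, so a benzylic and an aryl group must be placed on adjacent carbons without regiochemical confusion. The sensitive functions are the imide (opened by hydroxide or alkoxide, acidic N–H), the free phenol, the secondary alcohol beside a tertiary aryl ether, and the methylene between arene and maleimide, which base can deprotonate and then isomerise or oxidise. The feature that invites a short solution is that C3' and C4' are each bonded to an imide carbonyl (C2' and C5'). A sulfonyl group bridging them gives a six-membered thiomorpholine-3,5-dione 1,1-dioxide with two strongly acidified sulfone positions. These can be substituted one after the other from a symmetric core and then joined, with loss of SO2, to give the cis alkene inside the five-membered imide.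

## Retrosynthesis

**20 ⇒ 19.** The N1'–benzyl bond and the phenolic O–tert-butyl bond are cut. An N-substituent is needed because a free imide N–H would compete with the sulfone carbons for base and electrophile. The 2,4-dimethoxybenzyl group and the aryl tert-butyl ether both leave under one acid treatment. The C3 hydroxyl is left free throughout: it is hindered and far less acidic than any position that has to react. The forward step must cleave both groups by acidolysis without touching the chroman.

**19 ⇒ 16.** The C3'=C4' bond is cut and the two carbons are reconnected through SO2, giving the thiomorpholine-3,5-dione 1,1-dioxide 16. The neighbouring cuts are two successive cross-couplings on a dihalomaleimide, or condensation of an arylacetamide with an enolisable α-keto ester. The first needs a benzylic organometallic; the second suffers from enolisation of the keto ester. The sulfone precursor instead carries both substituents on sp3 carbons that are made by carbanion chemistry, and their configuration is irrelevant because both centres are erased. The forward reaction must monohalogenate one sulfone carbon, close the episulfone from the other and lose SO2 before base can damage the imide.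

**16 ⇒ 14 + 15.** The C6–aryl bond is cut. The aryl group goes on last. If it were introduced first, the aryl-bearing carbon would be the most acidic site and would capture the alkylating agent, giving a quaternary centre. The forward step is a Pd-catalysed α-arylation with 1-bromo-4-tert-butoxybenzene (15) at the unsubstituted CH2 of 14, in preference to the benzyl-bearing CH.

**14 ⇒ 13 + 8.** The bond between C2 of the heterocycle and the benzylic methylene is cut. The two sulfone positions of 13 are equivalent, so only mono- versus dialkylation has to be controlled, and an excess of the inexpensive core 13 does that. The electrophile is the benzylic bromide 8.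

**13 ⇒ 12 ⇒ 9 + 10.** The sulfone oxygens are removed to give sulfide 12. Its two imide C–N bonds are cut to thiodiglycolic anhydride (9) and 2,4-dimethoxybenzylamine (10). Oxidation is placed after imide formation because sulfonyldiacetic acids decarboxylate easily.

**8 ⇒ 7 ⇒ 6 ⇒ 5 ⇒ 1 + 2.** The C–Br bond of 8 comes from the benzylic alcohol of diol 7. One hydride reagent gives 7 from epoxy ester 6 by cleaving the benzylic C4–O bond and reducing the ester. The epoxide oxygen of 6 is introduced enantioselectively on chromene 5, a substrate class for which salen-manganese epoxidation is particularly reliable. Chromene 5 is cut at C3–C4 and O1–C2 to the salicylaldehyde 1 and the isobutenyl Grignard reagent 2. The arene and its 1,2,4-substitution pattern are bought with 1.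

## Roads not taken

**Alternative 1:** The chroman is cut at C4–C4a and C2–C3, so the arene, a vinyl unit (C4, C3) and an isopropenyl unit (C2 with its methyls) come from three components. The boron ate complex from isopropenylboronic ester A2 and vinyllithium A3 would react with aryl triflate A1 under Pd(OAc)2 and a chiral ferrocenyl bisphosphine. The arylpalladium species triggers a 1,2-shift of isopropenyl from boron to carbon and gives boronate A4, with C3 set by the catalyst and no ring closed. Oxidation of the C–B bond with retention, desilylation, Markovnikov hydroalkoxylation to close O1–C2 and ester reduction would reach diol 7.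
- Merits: it is convergent, the stereocentre arises in a catalytic C–C bond-forming event, and the oxygen is introduced stereospecifically.
- Weak points:
  - The ate complex carries two alkenyl groups, and nothing ensures that palladium activates the vinyl group while isopropenyl migrates, and not the reverse.
  - A4 is an allylic boronate, prone to 1,3-borotropic shift and protodeboronation.
  - The ortho-silyloxy triflate A1 is hindered and needs regioselective differentiation of a catechol.
  - The closing hydroalkoxylation passes through a tertiary cation next to a free allylic alcohol.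
- Comparison: about six operations are needed to reach 7, against three in the chosen plan, and the maleimide is left open. This road is the more convergent way to C3. The chosen plan sets against it the enantioselective epoxidation of a 2,2-dimethylchromene and a shorter fragment synthesis, and spends its single uncertain step on the maleimide.

**Alternative 2:** The arene itself is cut (C4a–C5, C4a–C8a, C7–C8, C6–C7) back to the acyclic diazo enone A5, which carries the C3 stereocentre and a tethered ethynyl ether. Irradiation would cause Wolff rearrangement. A ketene–alkyne [2+2] cycloaddition, four-electron ring opening and six-electron closure would then deliver chromanol A6, forming the pyran ring and the benzene ring in one operation.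
- Merits: complete regiocontrol of the arene substitution through the tether, and a cascade that builds two rings.
- Weak points:
  - A5 needs a long linear synthesis, and its ethynyl ether sits on a tertiary carbon. Such ethers fragment thermally to a ketene and an alkene.
  - The cascade creates an oxygen at C7 where the target has carbon, so triflation and a further C–C coupling are needed.
  - The benzene ring is built at considerable cost although it is commercially available with the right substitution in 1.
  - The stereocentre still has to be made by a separate asymmetric step.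
- Comparison: this road would be the better choice for an arene pattern that cannot be bought; here it can be. The chosen plan is much shorter and reaches the C7 carbon substituent directly from the ester of 1.

**Alternative 3:** The pyran is cut at C3–C4 and O1–C2. A chiral BINOL-derived phosphoric acid would ionise the o-hydroxybenzyl alcohol A7 to the quinone methide A8, which would add isobutenylboronate A9 to give the 3-boryl chroman A10, closing the ring and setting C3. Oxidation of the C–B bond and ester reduction would then give 7.
- Merits: two bonds, the ring and the stereocentre are made in one step from very simple partners. The chosen plan needs two steps for the same result (chromene formation and epoxidation), and the overall length to 7 is comparable.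
- Weak points:
  - A8 has no substituent on the methide carbon and carries an ester, so it forms reluctantly and oligomerises readily.
  - A9 has no hydrogen-bond donor through which the phosphate could organise it, and the stereocentre is created on the boronate carbon, remote from the catalyst's contact with the quinone methide oxygen.
  - The cationic intermediate has boron β to the tertiary cation and can lose the boryl group to give a prenylated phenol.
- Comparison: if high enantioselectivity could be secured, this road would equal the chosen chroman synthesis in length and surpass it in elegance. The chosen plan relies on an epoxidation whose selectivity with 2,2-dimethylchromenes is well established.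

None of the three alternatives addresses the maleimide.

Key step: step 9

Assumption: the (S,S)-salen manganese catalyst is taken to deliver the (3S,4S)-epoxide from chromene 5, as it does for closely related 2,2-dimethylchromenes; cleavage of the C4–O bond then leaves the (3S)-alcohol.

## Route

Step 1
Reactants: 1 methyl 4-formyl-3-hydroxybenzoate; 2 (2-methylprop-1-en-1-yl)magnesium bromide
Product: 5 methyl 2,2-dimethyl-2H-chromene-7-carboxylate, via allylic alcohol 3 (not isolated), via quinone methide 4 (not isolated)
Conditions: 2 (2.2 equiv), THF, −78 to −30 °C; AcOH quench; then PPTS (cat.), toluene, 80 °C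
Reagents that add atoms: none
Why: Grignard addition to the chelated aldehyde is much faster than to the methyl ester at low temperature and gives 3; acid-promoted loss of water gives the o-quinone methide 4, which closes by oxa-6π electrocyclisation (O1–C2) to the 2,2-dimethylchromene.

Step 2
Reactants: 5 methyl 2,2-dimethyl-2H-chromene-7-carboxylate
Product: 6 methyl (3S,4S)-3,4-epoxy-2,2-dimethylchroman-7-carboxylate (cis-fused epoxide)
Conditions: (S,S)-[N,N'-bis(3,5-di-tert-butylsalicylidene)cyclohexane-1,2-diaminato]MnCl (4 mol %), 4-phenylpyridine N-oxide (20 mol %), aq NaOCl (pH 11.3), CH2Cl2, 0 °C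
Reagents that add atoms: sodium hypochlorite, [Na+].[O-]Cl
Why: Jacobsen–Katsuki epoxidation; cis-disubstituted aryl-conjugated alkenes of the 2,2-dimethylchromene type are the best substrates for this catalyst, and the (S,S)-ligand should deliver oxygen to the face that gives the (3S,4S)-epoxide, which fixes C3.

Step 3
Reactants: 6 methyl (3S,4S)-3,4-epoxy-2,2-dimethylchroman-7-carboxylate
Product: 7 (3S)-7-(hydroxymethyl)-2,2-dimethylchroman-3-ol
Conditions: LiAlH4 (3 equiv), THF, 0 °C to rt; aqueous NaOH work-up
Reagents that add atoms: none
Why: Hydride reduction of the ester and regioselective hydride opening of the epoxide at benzylic C4 (C3 is shielded by the adjacent quaternary C2); the C3–O bond is not touched, so the configuration set in step 2 is retained.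

Step 4
Reactants: 7 (3S)-7-(hydroxymethyl)-2,2-dimethylchroman-3-ol
Product: 8 (3S)-7-(bromomethyl)-2,2-dimethylchroman-3-ol
Conditions: CBr4 (1.1 equiv), PPh3 (1.15 equiv), CH2Cl2, −10 to 0 °C
Reagents that add atoms: carbon tetrabromide, BrC(Br)(Br)Br
Why: Appel reaction; the primary benzylic alkoxyphosphonium ion is displaced by bromide rapidly, whereas the secondary alcohol beside the quaternary C2 resists backside displacement and is returned unchanged on work-up.

Step 5
Reactants: 9 thiodiglycolic anhydride (1,4-oxathiane-2,6-dione); 10 2,4-dimethoxybenzylamine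
Product: 12 4-(2,4-dimethoxybenzyl)thiomorpholine-3,5-dione, via amic acid 11 (not isolated)
Conditions: THF, rt; evaporate; then Ac2O, NaOAc, 90 °C
Reagents that add atoms: none
Why: Aminolysis of the cyclic anhydride gives the amic acid, and mixed-anhydride activation closes the six-membered imide (classical imide synthesis).

Step 6
Reactants: 12 4-(2,4-dimethoxybenzyl)thiomorpholine-3,5-dione
Product: 13 4-(2,4-dimethoxybenzyl)thiomorpholine-3,5-dione 1,1-dioxide
Conditions: mCPBA (2.3 equiv), CH2Cl2, 0 °C to rt
Reagents that add atoms: 3-chloroperoxybenzoic acid, OOC(=O)c1cccc(Cl)c1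
Why: Peracid oxidation of the sulfide through the sulfoxide to the sulfone; the imide and the dimethoxyarene are inert to the peracid under these conditions.

Step 7
Reactants: 8 (3S)-7-(bromomethyl)-2,2-dimethylchroman-3-ol; 13 4-(2,4-dimethoxybenzyl)thiomorpholine-3,5-dione 1,1-dioxide
Product: 14 4-(2,4-dimethoxybenzyl)-2-{[(3S)-3-hydroxy-2,2-dimethylchroman-7-yl]methyl}thiomorpholine-3,5-dione 1,1-dioxide (both epimers at C2)
Conditions: 13 (2.5 equiv), K2CO3 (1.2 equiv), DMF, 0 °C to rt
Reagents that add atoms: none
Why: SN2 C-alkylation of a sulfonyl- and carbonyl-stabilised carbanion by a benzylic bromide; the excess of symmetric 13 suppresses dialkylation, carbonate does not deprotonate the alcohol, and the new C2 centre is uncontrolled because it is erased in step 9.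

Step 8
Reactants: 14 4-(2,4-dimethoxybenzyl)-2-{[(3S)-3-hydroxy-2,2-dimethylchroman-7-yl]methyl}thiomorpholine-3,5-dione 1,1-dioxide; 15 1-bromo-4-tert-butoxybenzene
Product: 16 2-(4-tert-butoxyphenyl)-4-(2,4-dimethoxybenzyl)-6-{[(3S)-3-hydroxy-2,2-dimethylchroman-7-yl]methyl}thiomorpholine-3,5-dione 1,1-dioxide (mixture of diastereomers at C2 and C6)
Conditions: 15 (1.3 equiv), Pd(OAc)2 (5 mol %), P(tBu)3·HBF4 (10 mol %), K3PO4 (3 equiv), toluene, 90 °C
Reagents that add atoms: none
Why: Pd-catalysed α-arylation of a sulfonyl-stabilised C–H acid (oxidative addition, C-bound enolate, reductive elimination); the unsubstituted CH2 carbanion is less hindered than the benzyl-bearing CH, and the more acidic product stays deprotonated, which prevents a second arylation; the new centre is uncontrolled and later erased.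

Step 9
Reactants: 16 2-(4-tert-butoxyphenyl)-4-(2,4-dimethoxybenzyl)-6-{[(3S)-3-hydroxy-2,2-dimethylchroman-7-yl]methyl}thiomorpholine-3,5-dione 1,1-dioxide
Product: 19 3-(4-tert-butoxyphenyl)-1-(2,4-dimethoxybenzyl)-4-{[(3S)-3-hydroxy-2,2-dimethylchroman-7-yl]methyl}-1H-pyrrole-2,5-dione, via bromo sulfone 17 (not isolated), via episulfone 18 (not isolated)
Conditions: DBU (3 equiv), BrCl2C–CCl2Br (1.05 equiv, slow addition), THF, −20 °C to rt; AcOH quench
Reagents that add atoms: none
Why: Proposed new method: DBU removes the most acidic proton (at the aryl-bearing sulfone carbon), the carbanion takes Br+ from BrCl2C–CCl2Br (which collapses irreversibly to C2Cl4 and bromide) to give 17, a second deprotonation at the other sulfone carbon gives a carbanion that displaces bromide across sulfur in a 3-exo-tet closure to the bicyclic episulfone 18, and cheletropic loss of SO2 leaves the C3'=C4' bond of 19, i.e. a Ramberg–Bäcklund reaction with in situ halogenation. The closest known reaction type is the contraction of thiane 1,1-dioxides to cyclopentenes under in situ halogenation, together with the bromination of malonate-type carbanions by polyhaloalkanes and an amidine base; new here is that both sulfone carbons are also imide α-carbons and fully substituted. The lasting ring, the five-membered imide, is closed by ring contraction: its C3'–C4' bond forms in the 3-exo-tet step and the ring becomes the maleimide when SO2 leaves. No stereocentre is created, both labile centres of 16 are erased so the diastereomer mixture converges, and the ring permits only the cis alkene. The step needs monobromination followed by 1,3-elimination in preference to dibromination, imide opening and base-induced migration of the new double bond to the exocyclic benzylidene position. The high acidity of both positions allows a non-nucleophilic amidine in an aprotic solvent (no hydroxide is present), slow addition of one equivalent of the bromine donor keeps the intramolecular closure ahead of a second bromination, and the acidic quench limits exposure of 19 to base; the C3 hydroxyl is remote and is not deprotonated by DBU.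

Step 10
Reactants: 19 3-(4-tert-butoxyphenyl)-1-(2,4-dimethoxybenzyl)-4-{[(3S)-3-hydroxy-2,2-dimethylchroman-7-yl]methyl}-1H-pyrrole-2,5-dione
Product: 20 asperimide C, 3-{[(3S)-3-hydroxy-2,2-dimethylchroman-7-yl]methyl}-4-(4-hydroxyphenyl)-1H-pyrrole-2,5-dione
Conditions: CF3CO2H, anisole (10 equiv), 70 °C; then MeOH, aq NaHCO3 work-up
Reagents that add atoms: none
Why: Acidolysis (SN1) of the aryl tert-butyl ether and of the N-(2,4-dimethoxybenzyl) imide, with anisole trapping the benzylic cation; the bicarbonate/methanol work-up cleaves any trifluoroacetate formed at the C3 hydroxyl, and C3 cannot ionise next to the oxygen-bearing C2, so its configuration is kept.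

## Compound list

1 | methyl 4-formyl-3-hydroxybenzoate | COC(=O)c1ccc(C=O)c(O)c1 | starting material
2 | (2-methylprop-1-en-1-yl)magnesium bromide | CC(C)=C[Mg]Br | starting material
3 | methyl 3-hydroxy-4-(1-hydroxy-3-methylbut-2-en-1-yl)benzoate (racemic) | COC(=O)c1ccc(C(O)C=C(C)C)c(O)c1 | intermediate
4 | methyl 4-(3-methylbut-2-en-1-ylidene)-3-oxocyclohexa-1,5-diene-1-carboxylate (o-quinone methide) | COC(=O)C1=CC(=O)C(=CC=C(C)C)C=C1 | intermediate
5 | methyl 2,2-dimethyl-2H-chromene-7-carboxylate | COC(=O)c1ccc2C=CC(C)(C)Oc2c1 | intermediate
6 | methyl (3S,4S)-3,4-epoxy-2,2-dimethylchroman-7-carboxylate | CC1(C)Oc2cc(C(=O)OC)ccc2[C@@H]3O[C@H]13 | intermediate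
7 | (3S)-7-(hydroxymethyl)-2,2-dimethylchroman-3-ol | CC1(C)Oc2cc(CO)ccc2C[C@@H]1O | intermediate
8 | (3S)-7-(bromomethyl)-2,2-dimethylchroman-3-ol | CC1(C)Oc2cc(CBr)ccc2C[C@@H]1O | intermediate
9 | thiodiglycolic anhydride (1,4-oxathiane-2,6-dione) | O=C1CSCC(=O)O1 | starting material
10 | 2,4-dimethoxybenzylamine | COc1ccc(CN)c(OC)c1 | starting material
11 | 2-({2-[(2,4-dimethoxybenzyl)amino]-2-oxoethyl}sulfanyl)acetic acid | COc1ccc(CNC(=O)CSCC(=O)O)c(OC)c1 | intermediate
12 | 4-(2,4-dimethoxybenzyl)thiomorpholine-3,5-dione | COc1ccc(CN2C(=O)CSCC2=O)c(OC)c1 | intermediate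
13 | 4-(2,4-dimethoxybenzyl)thiomorpholine-3,5-dione 1,1-dioxide | COc1ccc(CN2C(=O)CS(=O)(=O)CC2=O)c(OC)c1 | intermediate
14 | 4-(2,4-dimethoxybenzyl)-2-{[(3S)-3-hydroxy-2,2-dimethylchroman-7-yl]methyl}thiomorpholine-3,5-dione 1,1-dioxide (both C2 epimers) | CC1(C)Oc2cc(CC3C(=O)N(Cc4ccc(OC)cc4OC)C(=O)CS3(=O)=O)ccc2C[C@@H]1O | intermediate
15 | 1-bromo-4-tert-butoxybenzene | CC(C)(C)Oc1ccc(Br)cc1 | starting material
16 | 2-(4-tert-butoxyphenyl)-4-(2,4-dimethoxybenzyl)-6-{[(3S)-3-hydroxy-2,2-dimethylchroman-7-yl]methyl}thiomorpholine-3,5-dione 1,1-dioxide (diastereomer mixture at C2 and C6) | CC1(C)Oc2cc(CC3C(=O)N(Cc4ccc(OC)cc4OC)C(=O)C(c4ccc(OC(C)(C)C)cc4)S3(=O)=O)ccc2C[C@@H]1O | intermediate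
17 | 2-bromo-2-(4-tert-butoxyphenyl)-4-(2,4-dimethoxybenzyl)-6-{[(3S)-3-hydroxy-2,2-dimethylchroman-7-yl]methyl}thiomorpholine-3,5-dione 1,1-dioxide | CC1(C)Oc2cc(CC3C(=O)N(Cc4ccc(OC)cc4OC)C(=O)C(Br)(c4ccc(OC(C)(C)C)cc4)S3(=O)=O)ccc2C[C@@H]1O | intermediate
18 | 1-(4-tert-butoxyphenyl)-3-(2,4-dimethoxybenzyl)-5-{[(3S)-3-hydroxy-2,2-dimethylchroman-7-yl]methyl}-6-thia-3-azabicyclo[3.1.0]hexane-2,4-dione 6,6-dioxide (episulfone) | CC1(C)Oc2cc(CC34C(=O)N(Cc5ccc(OC)cc5OC)C(=O)C3(c5ccc(OC(C)(C)C)cc5)S4(=O)=O)ccc2C[C@@H]1O | intermediate
19 | 3-(4-tert-butoxyphenyl)-1-(2,4-dimethoxybenzyl)-4-{[(3S)-3-hydroxy-2,2-dimethylchroman-7-yl]methyl}-1H-pyrrole-2,5-dione | CC1(C)Oc2cc(CC3=C(c4ccc(OC(C)(C)C)cc4)C(=O)N(Cc4ccc(OC)cc4OC)C3=O)ccc2C[C@@H]1O | intermediate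
20 | asperimide C, 3-{[(3S)-3-hydroxy-2,2-dimethylchroman-7-yl]methyl}-4-(4-hydroxyphenyl)-1H-pyrrole-2,5-dione | CC1(C)Oc2cc(CC3=C(c4ccc(O)cc4)C(=O)NC3=O)ccc2C[C@@H]1O | target

## Step count and least certain steps

Total: 10 steps. Longest linear sequence: 8 steps (steps 1, 2, 3, 4, 7, 8, 9, 10, from aldehyde 1). Steps 5 and 6 form the convergent branch.

**Step 9 (key step, proposed new method).** The likeliest failure is slow 1,3-displacement at a fully substituted, bromine-bearing carbon by a highly stabilised carbanion. Halogen exchange between molecules, a second bromination or reductive loss of bromine would then compete. Secondary risks are base-induced migration of the new double bond into the exocyclic benzylidene position and oxidation of the resulting extended carbanion. The fallback uses known sequential cross-coupling on a dihalomaleimide. It sets out from bromide 8 and amine 10 and comes back at 19.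
- 2,3-Dibromomaleic anhydride and 10 are condensed in hot AcOH to 3,4-dibromo-1-(2,4-dimethoxybenzyl)-1H-pyrrole-2,5-dione F3.
- Mono-Suzuki–Miyaura coupling of F3 with one equivalent of 4-tert-butoxyphenylboronic acid (Pd(PPh3)4, K2CO3, dioxane) gives 3-bromo-4-(4-tert-butoxyphenyl)-1-(2,4-dimethoxybenzyl)-1H-pyrrole-2,5-dione F4.
- Bromide 8 is silylated (Et3SiOTf, 2,6-lutidine) to (3S)-7-(bromomethyl)-2,2-dimethyl-3-(triethylsilyloxy)chroman F1.
- Zinc dust and LiCl in THF convert F1 into the benzylic zinc bromide F2.
- Negishi coupling of F2 with F4 (Pd(OAc)2, 2-dicyclohexylphosphino-2',6'-dimethoxybiphenyl, THF, rt) gives the triethylsilyl ether of 19, F5.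
- Aqueous AcOH in THF removes the silyl group and returns 19.

**Step 8.** Reductive elimination from palladium may be sluggish for so stabilised and hindered a carbanion, leading to hydrodebromination of 15 instead of coupling. Arylation could also stray to the benzyl-bearing carbon, or the free secondary alcohol could be oxidised through a palladium alkoxide. The fallback reverses the order of the two C–C bond formations. It sets out from 13, 15 and 8 and comes back at 16.
- An excess of the symmetric core 13 is arylated with 15 under the same catalyst to give 2-(4-tert-butoxyphenyl)-4-(2,4-dimethoxybenzyl)thiomorpholine-3,5-dione 1,1-dioxide F6.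
- F6 is converted with NaN(SiMe3)2 (2.2 equiv, THF, −78 °C) into its α,α'-dianion, which is alkylated by 8 at the less stabilised, non-arylated carbon to give 16.

**Step 10.** Cleavage of the N-benzyl bond of an imide may be incomplete under conditions the chroman tolerates, and tert-butyl or benzyl cations may alkylate the liberated phenol. The fallback exchanges the nitrogen instead of deprotecting it. It sets out from 19 and comes back at 20.
- Hydrolysis with KOH in aqueous EtOH, then acidification with citric acid, closes the maleic anhydride, 3-(4-tert-butoxyphenyl)-4-{[(3S)-3-hydroxy-2,2-dimethylchroman-7-yl]methyl}furan-2,5-dione F7.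
- Hexamethyldisilazane and MeOH in DMF convert F7 into the N-unsubstituted maleimide, 3-(4-tert-butoxyphenyl)-4-{[(3S)-3-hydroxy-2,2-dimethylchroman-7-yl]methyl}-1H-pyrrole-2,5-dione F8.
- Brief treatment of F8 with CF3CO2H in CH2Cl2 at rt removes the tert-butyl group and gives 20.

**Step 7.** Over-alkylation (at the same or the opposite sulfone carbon) may occur, and the hydroxy bromide 8 may self-condense if alkylation is slow. The fallback replaces alkylation by reductive Knoevenagel condensation, which can only give the mono-substituted product. It sets out from diol 7 and core 13 and comes back at 14; it also bypasses step 4.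
- MnO2 in CH2Cl2 oxidises the benzylic alcohol of 7 selectively to (3S)-3-hydroxy-2,2-dimethylchroman-7-carbaldehyde F9.
- F9 and 13 are condensed with catalytic L-proline in EtOH to the benzylidene compound F10.
- F10 is reduced in the same flask by diethyl 2,6-dimethyl-1,4-dihydropyridine-3,5-dicarboxylate (Hantzsch ester) to 14.

**Step 1.** The Grignard reagent may attack the ester, or the chromene may oligomerise under acid during dehydration. The fallback avoids a carbanionic reagent. It sets out from 1 and comes back at 5.
- A Petasis borono-Mannich reaction of 1 with dibenzylamine and 2-methylprop-1-enylboronic acid (EtOH, rt) gives methyl 4-[1-(dibenzylamino)-3-methylbut-2-en-1-yl]-3-hydroxybenzoate F11.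
- Heating F11 in toluene expels dibenzylamine and gives 5 through the same quinone methide 4.

## Further compounds

F1 | step 9 | (3S)-7-(bromomethyl)-2,2-dimethyl-3-(triethylsilyloxy)chroman | CC1(C)Oc2cc(CBr)ccc2C[C@@H]1O[Si](CC)(CC)CC
F2 | step 9 | {[(3S)-2,2-dimethyl-3-(triethylsilyloxy)chroman-7-yl]methyl}zinc bromide | CC1(C)Oc2cc(C[Zn]Br)ccc2C[C@@H]1O[Si](CC)(CC)CC
F3 | step 9 | 3,4-dibromo-1-(2,4-dimethoxybenzyl)-1H-pyrrole-2,5-dione | COc1ccc(CN2C(=O)C(Br)=C(Br)C2=O)c(OC)c1
F4 | step 9 | 3-bromo-4-(4-tert-butoxyphenyl)-1-(2,4-dimethoxybenzyl)-1H-pyrrole-2,5-dione | COc1ccc(CN2C(=O)C(Br)=C(c3ccc(OC(C)(C)C)cc3)C2=O)c(OC)c1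
F5 | step 9 | 3-(4-tert-butoxyphenyl)-1-(2,4-dimethoxybenzyl)-4-{[(3S)-2,2-dimethyl-3-(triethylsilyloxy)chroman-7-yl]methyl}-1H-pyrrole-2,5-dione | CC1(C)Oc2cc(CC3=C(c4ccc(OC(C)(C)C)cc4)C(=O)N(Cc4ccc(OC)cc4OC)C3=O)ccc2C[C@@H]1O[Si](CC)(CC)CC
F6 | step 8 | 2-(4-tert-butoxyphenyl)-4-(2,4-dimethoxybenzyl)thiomorpholine-3,5-dione 1,1-dioxide (racemic) | COc1ccc(CN2C(=O)CS(=O)(=O)C(c3ccc(OC(C)(C)C)cc3)C2=O)c(OC)c1
F7 | step 10 | 3-(4-tert-butoxyphenyl)-4-{[(3S)-3-hydroxy-2,2-dimethylchroman-7-yl]methyl}furan-2,5-dione | CC1(C)Oc2cc(CC3=C(c4ccc(OC(C)(C)C)cc4)C(=O)OC3=O)ccc2C[C@@H]1O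
F8 | step 10 | 3-(4-tert-butoxyphenyl)-4-{[(3S)-3-hydroxy-2,2-dimethylchroman-7-yl]methyl}-1H-pyrrole-2,5-dione | CC1(C)Oc2cc(CC3=C(c4ccc(OC(C)(C)C)cc4)C(=O)NC3=O)ccc2C[C@@H]1O
F9 | step 7 | (3S)-3-hydroxy-2,2-dimethylchroman-7-carbaldehyde | CC1(C)Oc2cc(C=O)ccc2C[C@@H]1O
F10 | step 7 | 4-(2,4-dimethoxybenzyl)-2-{[(3S)-3-hydroxy-2,2-dimethylchroman-7-yl]methylidene}thiomorpholine-3,5-dione 1,1-dioxide | CC1(C)Oc2cc(C=C3C(=O)N(Cc4ccc(OC)cc4OC)C(=O)CS3(=O)=O)ccc2C[C@@H]1O
F11 | step 1 | methyl 4-[1-(dibenzylamino)-3-methylbut-2-en-1-yl]-3-hydroxybenzoate (racemic) | COC(=O)c1ccc(C(C=C(C)C)N(Cc2ccccc2)Cc2ccccc2)c(O)c1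
A1 | alternative 1 | methyl 3-(tert-butyldimethylsilyloxy)-4-(trifluoromethylsulfonyloxy)benzoate | COC(=O)c1ccc(OS(=O)(=O)C(F)(F)F)c(O[Si](C)(C)C(C)(C)C)c1
A2 | alternative 1 | 4,4,5,5-tetramethyl-2-(prop-1-en-2-yl)-1,3,2-dioxaborolane | CC(=C)B1OC(C)(C)C(C)(C)O1
A3 | alternative 1 | vinyllithium | [Li]C=C
A4 | alternative 1 | methyl (S)-3-(tert-butyldimethylsilyloxy)-4-[3-methyl-2-(4,4,5,5-tetramethyl-1,3,2-dioxaborolan-2-yl)but-3-enyl]benzoate | COC(=O)c1ccc(C[C@@H](C(C)=C)B2OC(C)(C)C(C)(C)O2)c(O[Si](C)(C)C(C)(C)C)c1
A5 | alternative 2 | (6S)-6-(tert-butyldimethylsilyloxy)-4-diazo-7-(ethynyloxy)-7-methyloct-1-en-3-one | C=CC(=O)C(=[N+]=[N-])C[C@H](O[Si](C)(C)C(C)(C)C)C(C)(C)OC#C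
A6 | alternative 2 | (S)-3-(tert-butyldimethylsilyloxy)-2,2-dimethylchroman-7-ol | CC1(C)Oc2cc(O)ccc2C[C@@H]1O[Si](C)(C)C(C)(C)C
A7 | alternative 3 | methyl 3-hydroxy-4-(hydroxymethyl)benzoate | COC(=O)c1ccc(CO)c(O)c1
A8 | alternative 3 | methyl 4-methylidene-3-oxocyclohexa-1,5-diene-1-carboxylate (o-quinone methide) | COC(=O)C1=CC(=O)C(=C)C=C1
A9 | alternative 3 | 4,4,5,5-tetramethyl-2-(2-methylprop-1-en-1-yl)-1,3,2-dioxaborolane | CC(C)=CB1OC(C)(C)C(C)(C)O1
A10 | alternative 3 | methyl (S)-2,2-dimethyl-3-(4,4,5,5-tetramethyl-1,3,2-dioxaborolan-2-yl)chroman-7-carboxylate | CC1(C)Oc2cc(C(=O)OC)ccc2C[C@@H]1B3OC(C)(C)C(C)(C)O3
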